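**Retrosynthetic overview**

1. Ring A is released last. Its precursor, a 3,5-dimethoxy-2,6-bis(methoxymethoxy)-4-methylphenyl group, has MOM ethers beside the tether and methyl ethers beside the C-methyl. MOM removal and PhI(OAc)2 oxidation (loss of one methanol) can therefore only place OH next to the tether and OMe next to the methyl.
2. Ring B (C1'–C6': carbonyls at C1' and C4', hydroxyls at C2' and C5', tether on C3', methyl on C6') is the dienol of a cyclohexane-1,2,4,5-tetraone. It consists of two 2-oxoacyl units, C3'–C4'–C5' and C6'–C1'–C2', joined head to tail. Cutting C2'–C3' and C5'–C6' gives a tethered ethyl 2-oxoheptadecanoate and ethyl 2-oxobutanoate (crossed double Claisen [3+3] annulation).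
3. The tethered 2-oxo ester comes from an ω-bromopentadecyl arene (Grignard reagent plus diethyl oxalate). That bromide comes from the aryllithium of the MOM-protected arene and 1,15-dibromopentadecane, made from pentadecanolide by reduction and Appel bromination.
4. The arene comes from 2,6-dimethoxytoluene by dibromination at C3 and C5, hydroxylation and MOM protection.
5. Ring order: the benzene ring that becomes ring A is bought; ring B is built in step 8 at its final oxidation level; ring A is oxidised to the quinone in step 10.

Key step: step 8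

Remark on the chemistry: the target has no stereocentre and no stereogenic double bond. Both quinones are drawn as one of their tautomers, and primed locants refer to ring B.

**Route**

Step 1
Reactants: 1 2,6-dimethoxytoluene
Product: 2 1,5-dibromo-2,4-dimethoxy-3-methylbenzene
Conditions: NBS (2.1 equiv), MeCN, 0 °C to rt, dark
Reagents that add atoms: N-bromosuccinimide, O=C1CCC(=O)N1Br
Why: Electrophilic aromatic bromination: C3 and C5 are each ortho to one methoxy group and para to the other while C4 is meta to both, so two equivalents of NBS should brominate C3 and C5 only and leave the benzylic methyl untouched in the absence of a radical initiator.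

Step 2
Reactants: 2 1,5-dibromo-2,4-dimethoxy-3-methylbenzene
Product: 3 4,6-dimethoxy-5-methylbenzene-1,3-diol
Conditions: Pd2(dba)3 (cat.), tBuXPhos (cat.), KOH, 1,4-dioxane/H2O, 100 °C, degassed; then 1 M HCl, 0 °C
Reagents that add atoms: potassium hydroxide, [K+].[OH-]
Why: Palladium-catalysed hydroxylation of aryl bromides (Buchwald–Hartwig-type C–O coupling with hydroxide): each C–Br bond adds oxidatively to zerovalent palladium, bromide is exchanged for hydroxide and the bulky biaryl phosphine drives C–O reductive elimination, the two meta-related bromides reacting independently, while exclusion of air protects the electron-rich resorcinolate.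

Step 3
Reactants: 3 4,6-dimethoxy-5-methylbenzene-1,3-diol
Product: 4 1,5-bis(methoxymethoxy)-2,4-dimethoxy-3-methylbenzene
Conditions: NaH (2.4 equiv), DMF, 0 °C; MOMCl (2.5 equiv), 0 °C to rt
Reagents that add atoms: chloromethyl methyl ether, COCCl
Why: Williamson ether synthesis: the bis-phenoxide is O-alkylated by MOMCl to give acetal ethers that survive organolithium, Grignard and ethoxide conditions, direct the later lithiation and mark the two oxygens that must end as OH and C=O next to the tether.

Step 4
Reactants: 5 oxacyclohexadecan-2-one (pentadecanolide)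
Product: 6 pentadecane-1,15-diol
Conditions: LiAlH4, THF, 0 °C to reflux; then H2O, aq NaOH
Reagents that add atoms: none
Why: Hydride reduction of an ester: LiAlH4 opens the macrolactone to the α,ω-diol, which fixes the chain at fifteen carbons.

Step 5
Reactants: 6 pentadecane-1,15-diol
Product: 7 1,15-dibromopentadecane
Conditions: CBr4 (2.6 equiv), PPh3 (2.6 equiv), CH2Cl2/THF, 0 °C to rt
Reagents that add atoms: carbon tetrabromide, BrC(Br)(Br)Br
Why: Appel reaction: both primary alcohols are activated as alkoxyphosphonium ions and displaced by bromide (SN2) under neutral conditions.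

Step 6
Reactants: 4 1,5-bis(methoxymethoxy)-2,4-dimethoxy-3-methylbenzene; 7 1,15-dibromopentadecane
Product: 9 3-(15-bromopentadecyl)-1,5-dimethoxy-2,4-bis(methoxymethoxy)-6-methylbenzene, via aryllithium 8 (not isolated)
Conditions: n-BuLi (1.1 equiv), THF, 0 °C; then added to 7 (4 equiv), THF/DMPU, −40 °C to rt
Reagents that add atoms: none
Why: Directed ortho-metalation followed by SN2 alkylation: the only ring hydrogen lies between the two MOM ethers, which coordinate n-BuLi and acidify that C–H, and the resulting aryllithium displaces one bromide of 7, the excess of dibromide and the inverse addition holding back a second substitution (unreacted 7 is recovered by chromatography).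

Step 7
Reactants: 9 3-(15-bromopentadecyl)-1,5-dimethoxy-2,4-bis(methoxymethoxy)-6-methylbenzene; 10 diethyl oxalate
Product: 12 ethyl 17-[3,5-dimethoxy-2,6-bis(methoxymethoxy)-4-methylphenyl]-2-oxoheptadecanoate, via Grignard reagent 11 (not isolated)
Conditions: Mg, I2 (cat.), THF, 45 °C; then added to 10 (3 equiv), THF, −78 °C; aq NH4Cl
Reagents that add atoms: none
Why: Grignard acylation with an oxalate diester: the primary alkylmagnesium bromide adds once to diethyl oxalate at −78 °C because the tetrahedral magnesium alkoxide is stable at that temperature and the oxalate is in excess, so the 2-oxo ester is released only on quench, and the aryl methyl and MOM ethers are inert to the Grignard reagent.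

Step 8
Reactants: 12 ethyl 17-[3,5-dimethoxy-2,6-bis(methoxymethoxy)-4-methylphenyl]-2-oxoheptadecanoate; 13 ethyl 2-oxobutanoate
Product: 15 2-{14-[3,5-dimethoxy-2,6-bis(methoxymethoxy)-4-methylphenyl]tetradecyl}-3,6-dihydroxy-5-methylcyclohexa-2,5-diene-1,4-dione, via linear trioxo ester 14 (not isolated)
Conditions: 12 premixed with 13 (5 equiv), added to NaOEt (7 equiv), EtOH/THF, 0 °C to rt, then 50 °C; then 1 M HCl, 0 °C
Reagents that add atoms: none
Why: Proposed new method: ethoxide reversibly generates the C3 enolates of both 2-oxo esters; the enolate of 13, present in excess, attacks the ester carbonyl of 12 (intermolecular Claisen condensation, forming C5'–C6') to give the linear 2,4,5-trioxo ester 14, whose C6 methylene, now alpha to a 1,2-diketone, is deprotonated and attacks the remaining ester carbonyl (forming C2'–C3'), the complementary order of events leading to the same ring. This second, Dieckmann-type Claisen step closes ring B by 6-exo-trig acyl substitution as a cyclohexane-1,2,4,5-tetraone, which enolises to the 2,5-dihydroxy-1,4-benzoquinone and is held by ethoxide as its dianion, a sink that should draw the reversible Claisen and aldol equilibria toward the ring. The closest known reaction type is the alkoxide-mediated double Claisen self-condensation of 2-oxoalkanoic esters to 3,6-dialkyl-2,5-dihydroxy-1,4-benzoquinones; what has not been shown is the crossed pairing of two different 2-oxo esters. No stereocentre is formed, since the transient CH(CH3) centre of 14 is lost on enolisation, and the head-to-tail regiochemistry is inherent because each partner has one nucleophilic carbon (C3) and one acyl-transfer carbon (C1). The selectivity that matters is crossed against self-condensation, which the substrate cannot impose and which is set by premixing 12 with a fivefold excess of the cheap ester 13 so that 12 should meet mostly enolates of 13, while the small symmetric self-dimer 2,5-dihydroxy-3,6-dimethyl-1,4-benzoquinone is removed by chromatography and the aryl methyl and MOM ethers are inert to ethoxide.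

Step 9
Reactants: 15 2-{14-[3,5-dimethoxy-2,6-bis(methoxymethoxy)-4-methylphenyl]tetradecyl}-3,6-dihydroxy-5-methylcyclohexa-2,5-diene-1,4-dione
Product: 16 2-[14-(2,6-dihydroxy-3,5-dimethoxy-4-methylphenyl)tetradecyl]-3,6-dihydroxy-5-methylcyclohexa-2,5-diene-1,4-dione
Conditions: 3 M aq HCl/THF, 50 °C, argon
Reagents that add atoms: none
Why: Acid-catalysed acetal hydrolysis: protonation of the MOM ethers releases the two phenols with formaldehyde and methanol, whereas the aryl methyl ethers and the acid-stable dihydroxyquinone are untouched and no free ring position is available for hydroxymethylation.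

Step 10
Reactants: 16 2-[14-(2,6-dihydroxy-3,5-dimethoxy-4-methylphenyl)tetradecyl]-3,6-dihydroxy-5-methylcyclohexa-2,5-diene-1,4-dione
Product: 17 2,5-dihydroxy-3-[14-(2-hydroxy-5-methoxy-4-methyl-3,6-dioxocyclohexa-1,4-dien-1-yl)tetradecyl]-6-methylcyclohexa-2,5-diene-1,4-dione (target, CNP0130251.0)
Conditions: PhI(OAc)2 (1.05 equiv), MeCN/H2O, 0 °C
Reagents that add atoms: water, O
Why: Oxidative demethylation of a p-methoxyphenol with trivalent iodine: ligand exchange of a phenol OH on PhI(OAc)2 and two-electron oxidation give a cation that water captures at the methoxy-bearing para carbon, and loss of methanol gives the quinone with OH beside the tether and OMe beside the methyl; the two phenols are symmetry-equivalent, capture at the ortho methoxy carbon would lead after tautomerisation to the same hydroxyquinone, and ring B is already at the quinone level with no free ring position.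

**Compound list**

1 | 2,6-dimethoxytoluene (1,3-dimethoxy-2-methylbenzene) | COc1cccc(OC)c1C | starting material
2 | 1,5-dibromo-2,4-dimethoxy-3-methylbenzene | COc1c(Br)cc(Br)c(OC)c1C | intermediate
3 | 4,6-dimethoxy-5-methylbenzene-1,3-diol | COc1c(O)cc(O)c(OC)c1C | intermediate
4 | 1,5-bis(methoxymethoxy)-2,4-dimethoxy-3-methylbenzene | COCOc1cc(OCOC)c(OC)c(C)c1OC | intermediate
5 | oxacyclohexadecan-2-one (pentadecanolide) | O=C1CCCCCCCCCCCCCCO1 | starting material
6 | pentadecane-1,15-diol | OCCCCCCCCCCCCCCCO | intermediate
7 | 1,15-dibromopentadecane | BrCCCCCCCCCCCCCCCBr | intermediate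
8 | [2,6-bis(methoxymethoxy)-3,5-dimethoxy-4-methylphenyl]lithium | [Li]c1c(OCOC)c(OC)c(C)c(OC)c1OCOC | intermediate
9 | 3-(15-bromopentadecyl)-1,5-dimethoxy-2,4-bis(methoxymethoxy)-6-methylbenzene | BrCCCCCCCCCCCCCCCc1c(OCOC)c(OC)c(C)c(OC)c1OCOC | intermediate
10 | diethyl oxalate | CCOC(=O)C(=O)OCC | starting material
11 | {15-[3,5-dimethoxy-2,6-bis(methoxymethoxy)-4-methylphenyl]pentadecyl}magnesium bromide | Br[Mg]CCCCCCCCCCCCCCCc1c(OCOC)c(OC)c(C)c(OC)c1OCOC | intermediate
12 | ethyl 17-[3,5-dimethoxy-2,6-bis(methoxymethoxy)-4-methylphenyl]-2-oxoheptadecanoate | CCOC(=O)C(=O)CCCCCCCCCCCCCCCc1c(OCOC)c(OC)c(C)c(OC)c1OCOC | intermediate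
13 | ethyl 2-oxobutanoate | CCOC(=O)C(=O)CC | starting material
14 | ethyl 20-[3,5-dimethoxy-2,6-bis(methoxymethoxy)-4-methylphenyl]-3-methyl-2,4,5-trioxoicosanoate (racemic, enolisable) | CCOC(=O)C(=O)C(C)C(=O)C(=O)CCCCCCCCCCCCCCCc1c(OCOC)c(OC)c(C)c(OC)c1OCOC | intermediate
15 | 2-{14-[3,5-dimethoxy-2,6-bis(methoxymethoxy)-4-methylphenyl]tetradecyl}-3,6-dihydroxy-5-methylcyclohexa-2,5-diene-1,4-dione | COCOc1c(CCCCCCCCCCCCCCC2=C(O)C(=O)C(C)=C(O)C2=O)c(OCOC)c(OC)c(C)c1OC | intermediate
16 | 2-[14-(2,6-dihydroxy-3,5-dimethoxy-4-methylphenyl)tetradecyl]-3,6-dihydroxy-5-methylcyclohexa-2,5-diene-1,4-dione | COc1c(C)c(OC)c(O)c(CCCCCCCCCCCCCCC2=C(O)C(=O)C(C)=C(O)C2=O)c1O | intermediate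
17 | 2,5-dihydroxy-3-[14-(2-hydroxy-5-methoxy-4-methyl-3,6-dioxocyclohexa-1,4-dien-1-yl)tetradecyl]-6-methylcyclohexa-2,5-diene-1,4-dione | COC1=C(C)C(=O)C(O)=C(CCCCCCCCCCCCCCC2=C(O)C(=O)C(C)=C(O)C2=O)C1=O | target

**Step count**

Total: 10 steps. Longest linear sequence: 8 steps (steps 1, 2, 3, 6, 7, 8, 9, 10 from 1); the chain branch from 5 (steps 4 and 5) joins at step 6.

**Steps most likely to fail**

Step 8 (crossed double Claisen annulation, the one step beyond known chemistry). The two 2-oxo esters may condense mainly with themselves. The enolates may also add to the ketone carbonyls (aldol) and the adducts lactonise irreversibly, so that little of the crossed ring forms. The fallback builds ring B by known reductive C-alkylation of a preformed dihydroxyquinone; it sets out from 9 and returns at 15.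
- Dehydrobromination of 9 with KOtBu in THF should give 1,5-dimethoxy-2,4-bis(methoxymethoxy)-6-methyl-3-(pentadec-14-en-1-yl)benzene F1.
- Lemieux–Johnson cleavage (OsO4 cat., NaIO4, 2,6-lutidine, dioxane/H2O) should shorten F1 by one carbon to 14-[3,5-dimethoxy-2,6-bis(methoxymethoxy)-4-methylphenyl]tetradecanal F2.
- Separately, commercial 1,2,4,5-tetramethoxybenzene is lithiated (n-BuLi, THF) and methylated with MeI to 1,2,4,5-tetramethoxy-3-methylbenzene F3.
- F3 is oxidised with (NH4)2Ce(NO3)6 in MeCN/H2O to 2,5-dimethoxy-3-methylcyclohexa-2,5-diene-1,4-dione F4.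
- F4 is hydrolysed (aq NaOH, then HCl) to 2,5-dihydroxy-3-methylcyclohexa-2,5-diene-1,4-dione F5.
- Proline-catalysed three-component reductive alkylation of F5 with F2 and Hantzsch ester (CH2Cl2, rt) should give 15. The Knoevenagel adduct at the only free ring carbon of F5 is reduced in situ, and the route continues with step 9.

Step 6 (aryllithium alkylation with the dibromide). The hindered, doubly chelated aryllithium may substitute slowly, so that dehydrobromination of the alkyl bromide and a second substitution on the product already formed compete. The fallback uses a monofunctional electrophile and installs the bromide afterwards; it sets out from 6 and 4 and returns at 9.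
- Selective monobromination of 6 with 48% aq HBr in refluxing toluene should give 15-bromopentadecan-1-ol F6.
- Silylation (TBSCl, imidazole, DMF) gives [(15-bromopentadecyl)oxy](tert-butyl)dimethylsilane F7.
- Aryllithium 8, generated from 4 as in step 6, is alkylated with F7 (THF/DMPU) to tert-butyl({15-[3,5-dimethoxy-2,6-bis(methoxymethoxy)-4-methylphenyl]pentadecyl}oxy)dimethylsilane F8.
- Desilylation (Bu4NF, THF) gives 15-[3,5-dimethoxy-2,6-bis(methoxymethoxy)-4-methylphenyl]pentadecan-1-ol F9.
- Appel bromination (CBr4, PPh3, imidazole, CH2Cl2) converts F9 into 9.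

Step 2 (double hydroxylation). The second C–O coupling may stall, hydrodebromination may compete, and the electron-rich resorcinolate may be oxidised by traces of air in hot alkali. The fallback replaces direct C–O coupling by C–B bond formation and mild oxidation; it sets out from 2 and returns at 3.
- Double Miyaura borylation (B2pin2, PdCl2(dppf), KOAc, dioxane, 90 °C) should give 2,2'-(4,6-dimethoxy-5-methyl-1,3-phenylene)bis(4,4,5,5-tetramethyl-1,3,2-dioxaborolane) F10.
- Oxidation of both C–B bonds (H2O2, aq NaOH, THF, 0 °C, then acidification) gives 3, which is protected at once as in step 3.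

**Further compounds**

F1 | step 8 | 1,5-dimethoxy-2,4-bis(methoxymethoxy)-6-methyl-3-(pentadec-14-en-1-yl)benzene | C=CCCCCCCCCCCCCCc1c(OCOC)c(OC)c(C)c(OC)c1OCOC
F2 | step 8 | 14-[3,5-dimethoxy-2,6-bis(methoxymethoxy)-4-methylphenyl]tetradecanal | O=CCCCCCCCCCCCCCc1c(OCOC)c(OC)c(C)c(OC)c1OCOC
F3 | step 8 | 1,2,4,5-tetramethoxy-3-methylbenzene | COc1cc(OC)c(OC)c(C)c1OC
F4 | step 8 | 2,5-dimethoxy-3-methylcyclohexa-2,5-diene-1,4-dione | COC1=CC(=O)C(OC)=C(C)C1=O
F5 | step 8 | 2,5-dihydroxy-3-methylcyclohexa-2,5-diene-1,4-dione | OC1=CC(=O)C(O)=C(C)C1=O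
F6 | step 6 | 15-bromopentadecan-1-ol | OCCCCCCCCCCCCCCCBr
F7 | step 6 | [(15-bromopentadecyl)oxy](tert-butyl)dimethylsilane | CC(C)(C)[Si](C)(C)OCCCCCCCCCCCCCCCBr
F8 | step 6 | tert-butyl({15-[3,5-dimethoxy-2,6-bis(methoxymethoxy)-4-methylphenyl]pentadecyl}oxy)dimethylsilane | CC(C)(C)[Si](C)(C)OCCCCCCCCCCCCCCCc1c(OCOC)c(OC)c(C)c(OC)c1OCOC
F9 | step 6 | 15-[3,5-dimethoxy-2,6-bis(methoxymethoxy)-4-methylphenyl]pentadecan-1-ol | OCCCCCCCCCCCCCCCc1c(OCOC)c(OC)c(C)c(OC)c1OCOC
F10 | step 2 | 2,2'-(4,6-dimethoxy-5-methyl-1,3-phenylene)bis(4,4,5,5-tetramethyl-1,3,2-dioxaborolane) | COc1c(B2OC(C)(C)C(C)(C)O2)cc(B3OC(C)(C)C(C)(C)O3)c(OC)c1C
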